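**The ratio.** The ratio of target to the form it falls into, once the falling stops, is what we want from these runs. Alpha is the asked flask, followed so far; theta is the earlier run with less second substrate.

in all of them: starting material 0.20 M; gas 14 mM (held)
- alpha: second substrate 0.20 M; catalyst 2 mM; the very flask that is asked about, followed so far
- theta: second substrate 0.10 M; catalyst 2 mM; run made earlier
- flask: second substrate 0.200 M; catalyst 2.0 mM; time 20 h

- alpha (time / h: target / %): 1.00: 25.5; 3.00: 41.5; 6.00: 32.8; 8.00: 26.1; 12.0: 20.9
- theta (time / h: target / %): 0.333: 9.9; 1.00: 26.7; 2.00: 38.5; 3.00: 41.9; 4.00: 40.3

(scatter of a reading: 0.3 percentage points)

- target that was removed still counts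
- at the start none of the gas is in solution
- additions bring no volume worth counting

- north-west: at 20 h add starting material, 50.0 % of the amount charged, then wait 20 h
- south-west: at 20 h take out 90 % of the target then present, then wait 20 h
- north: at 20 h add catalyst, 100 % of the amount charged, then wait 20 h
- west: change nothing and wait 20 h more

- target, in percent of the starting material first charged, at 20 h
- the remedy with the largest gain of target, or "none" below 2 percentage points (north-west / south-west / north / west / none)
- target present, with what was taken out counted in, in percent of the starting material first charged, after north
- target present, with what was taken out counted in, in percent of the starting material first charged, after west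

**Rung one.** Theta gains 9.9 % in its first 0.333 h, a pace that would reach its top reading of 41.9 % in 1.41 h. At 3.00 h alpha reads 41.5 %, close to theta's 41.9 %, although it was charged with twice the second substrate.

**Rung two.** Then alpha falls, and we read the fall as a first-order approach to a rest. Its last three readings give a factor of 0.513 per 2.00 h, a half-time of 2.08 h, longer than that 1.41 h. The rest lies at 19.0 %. This reading is the plateau share s, the fraction of the reacted charge standing as target when target and its unseen form balance, which is thermodynamic control.

**Rung three.** The asked time is 9.62 such half-times, far longer, so we expect alpha to stand at s. If the fall is reversible, taking out 90 % of the target lets the rest refill, and we reckon a gain of 14 percentage points, what was taken out counted in. For adding 50.0 % more starting material we reckon 9.5 points, which is less. We take catalyst or waiting to leave s unchanged, so we name south-west.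

**The forecast.** It reads the slowing as “late catalyst death”, and gives 18 % now, none as best, 6 % after north and 17.5 % after west. We differ on best, and on north, where we hold to s at 19.0 %.

**The result.** The flask gives 19.6 % at 20 h, and south-west gains 14 points, ahead of north-west's 9.8 points, while north gives 19.6 % and west 19.6 %.

    second substrate + coupling partner + catalyst → catalyst + second product (k = 0.340 M⁻² s⁻¹)
    starting material + coupling partner + catalyst → catalyst + target (k = 6.00 M⁻² s⁻¹)
    gas ⇌ coupling partner, rate k3*(csat - [coupling partner]) (kL = 0.00400 s⁻¹)
    target + catalyst ⇌ isomer of the product + catalyst, rate k4*[catalyst]*[target] forward; the back reaction follows from the equilibrium constant (K = 4.10, k = 0.0550 M⁻¹ s⁻¹)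

**The balance.** In the flask the turning of target into isomer of the product has half its turnover up to 20 h behind it by 3.70 h, and starting material is down to 0.522 % at 10.0 h, earlier than 20 h. At 20 h the flask's target stands near our reading s (19.0 %), with isomer of the product at 80.4 % and catalyst at 100 %. The neighbour flask with 8.0 × 10⁻⁴ M of catalyst holds 73.8 % isomer of the product and 25.1 % target after 20.0 h, still 6.1 points above s.

The data stem from a simulated flask on assumed constants; scatter was added.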